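**Plan**
1. Retrosynthesis of the side chain: the dioxane is opened at O2′–C3′ (intramolecular SN2 of a hydroperoxide on a mesylate) and at O1′–C6′ (Co-mediated peroxidation of a 1,1-disubstituted alkene). The chain is then cut at C6′–CH2 (B-alkyl Suzuki), at C2–CH=CH2 (Stille) and at the propanoate Cα–C3′ bond (aldol).
2. Retrosynthesis of the bicycle: the C5=C6 alkene of ring B (C4a, C5, C6, C7, C8, C8a) goes back by reductive 1,3-transposition to a 2-methylcyclohex-2-enone with C5=O. Taking C6 and its methyl out from between C5 and C7 leaves a cis-hydrindan-1-one, itself the formal Diels–Alder adduct of cyclopent-2-enone and a 3-silyloxy-2,4-dimethylpenta-1,3-diene (cuts C1–C8a and C4–C4a).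
3. Enabling feature: ring B is a 1-methylcyclohexene whose C5=C6(Me) unit sits next to ring-fusion carbon C4a, with C7 a plain CH2. This is the C(=O)–C(Me)=CH pattern that a chloro(methyl)carbene writes between a ketone carbon and its α-CH2 when it expands a cyclopentanone silyl enol ether by one carbon.
4. Forward order: ring A by Michael/Michael annulation onto cyclopentenone, ring B by 5→6 ring expansion, enone to alkene, enol triflate, vinyl, Suzuki with the side-chain iodide, and the 1,2-dioxane last.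
5. Stereochemistry: C4a/C8a come from the catalyst-controlled conjugate addition and the cis ring closure. Cα and C3′ come from an Evans syn aldol, with C3′ inverted in the peroxide ring closure. C6′ is not controlled (radical peroxidation) and its epimer is separated.

Key step: step 5

Remark: locants C1–C8a are those of the target's hexahydronaphthalene and are used for all earlier intermediates too; the dioxane atoms are primed and Cα is the propanoate α-carbon.
Remark: no reagent-controlled method is known for a tertiary peroxy stereocentre of this kind, so C6′ is formed as both epimers in step 17 and the unwanted one is removed after step 18.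
Remark: in step 3 the catalyst enantiomer needed is the one whose enone complex leaves the Si face of Cβ open; the (S)-series is assumed from the usual α-C–H···O binding model.

**Step 1**
Reactants: 1 2,4-dimethylpentan-3-one
Product: 3 2,4-dimethylpent-1-en-3-one, via 2-bromo-2,4-dimethylpentan-3-one 2 (not isolated)
Conditions: Br2, CH2Cl2, 0 °C; then LiBr, Li2CO3, DMF, 130 °C
Reagents that add atoms: none
Why: α-Bromination of the symmetrical ketone through its enol gives the tertiary bromide, and E2 dehydrobromination can then only give the isopropenyl ketone; no stereocentre is involved.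

**Step 2**
Reactants: 3 2,4-dimethylpent-1-en-3-one
Product: 4 tert-butyl[(2,4-dimethylpenta-1,3-dien-3-yl)oxy]dimethylsilane
Conditions: TBSOTf, Et3N, CH2Cl2, 0 °C
Reagents that add atoms: tert-butyldimethylsilyl trifluoromethanesulfonate, CC(C)(C)[Si](C)(C)OS(=O)(=O)C(F)(F)F
Why: Soft enolisation with a silyl triflate and an amine; the isopropyl α-H is the only acidic C–H, so the tetrasubstituted silyl dienol ether forms regiospecifically.

**Step 3**
Reactants: 4 tert-butyl[(2,4-dimethylpenta-1,3-dien-3-yl)oxy]dimethylsilane; 5 cyclopent-2-en-1-one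
Product: 7 (3aS,7aS)-5-[(tert-butyldimethylsilyl)oxy]-4,4,6-trimethyl-2,3,3a,4,7,7a-hexahydro-1H-inden-1-one, via Michael adduct 6 (not isolated)
Conditions: (S)-o-tolyl-CBS oxazaborolidine·HNTf2 (20 mol %), toluene, −40 → 0 °C
Reagents that add atoms: none
Why: Oxazaborolidinium-catalysed Mukaiyama–Michael addition of the Me2C= terminus of 4 to the Si face of the enone Cβ (catalyst control, sets C8a), followed by 6-endo Michael closure of the resulting cyclopentenyl silyl enol ether onto the isopropenyl ketone (sets C4a cis, the only low-strain hydrindanone fusion), is a formal Diels–Alder reaction with "para" regiochemistry that leaves C2 as its silyl enol ether.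

**Step 4**
Reactants: 7 (3aS,7aS)-5-[(tert-butyldimethylsilyl)oxy]-4,4,6-trimethyl-2,3,3a,4,7,7a-hexahydro-1H-inden-1-one
Product: 9 (3aS,7aS)-5-[(tert-butyldimethylsilyl)oxy]-4,4,6-trimethyl-1-[(trimethylsilyl)oxy]-3a,4,7,7a-tetrahydro-3H-indene, via lithium enolate 8 (not isolated)
Conditions: LDA, TMSCl, THF, −78 °C; Et3N
Reagents that add atoms: chlorotrimethylsilane, C[Si](C)(C)Cl
Why: Kinetic deprotonation with internal silyl quench takes the cyclopentanone α-CH2 (C7) and not the ring-fusion α-CH, giving the less substituted silyl enol ether C5=C7 without touching C4a or C8a.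

**Step 5**
Reactants: 9 (3aS,7aS)-5-[(tert-butyldimethylsilyl)oxy]-4,4,6-trimethyl-1-[(trimethylsilyl)oxy]-3a,4,7,7a-tetrahydro-3H-indene
Product: 11 (4aS,8aS)-6-[(tert-butyldimethylsilyl)oxy]-2,5,5,7-tetramethyl-4a,5,8,8a-tetrahydronaphthalen-1(4H)-one, via siloxy chlorocyclopropane 10 (not isolated)
Conditions: CH3CHCl2, n-BuLi, Et2O, −40 → −20 °C; then PhMe, 2,6-lutidine, 100 °C
Reagents that add atoms: 1,1-dichloroethane, CC(Cl)Cl
Why: 1,1-Dichloroethyllithium (from CH3CHCl2 and n-BuLi) transfers chloro(methyl)carbene to the C5=C7 trimethylsilyl enol ether in a cheletropic [2+1] addition that closes the three-membered ring C5–C6–C7 of 10; on heating, the cyclopropyl chloride ionises with concerted disrotatory cleavage of the C5–C7 bond (cyclopropyl-to-allyl opening, pushed by the siloxy oxygen), and the 2-siloxyallyl cation loses Me3SiCl to give the 2-methylcyclohex-2-enone. The closest known reaction type is the halocarbene ring expansion of cyclic silyl enol ethers to 2-halo- or 2-methylcycloalk-2-enones. Ring B is not closed in this step but grows out of the cyclopentane: C6 with its methyl is inserted between C5 and C7, and the zero bridge of the bicyclo[3.1.0]hexane becomes the C5(=O)–C6(Me)=C7 unit of the six-membered ring. No new stereocentre survives (C5, C6 and C7 end sp2) and C4a/C8a are not touched; the thermolysis is kept neutral and amine-buffered so that C4a–H, now α to the carbonyl, does not epimerise. The step needs chemoselectivity between two silyl enol ethers, which the substrate secures because the ring-A enol ether is tetrasubstituted, carries the bulky TBS group and is flanked by the quaternary C1. It also needs regioselectivity in the opening, which is fixed because only the bond opposite the C–Cl carbon can break, placing C=O at C5 and the methyl at C6.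

**Step 6**
Reactants: 11 (4aS,8aS)-6-[(tert-butyldimethylsilyl)oxy]-2,5,5,7-tetramethyl-4a,5,8,8a-tetrahydronaphthalen-1(4H)-one
Product: 12 N'-[(4aS,8aS)-6-[(tert-butyldimethylsilyl)oxy]-2,5,5,7-tetramethyl-4a,5,8,8a-tetrahydronaphthalen-1(4H)-ylidene]-4-methylbenzenesulfonohydrazide
Conditions: TsNHNH2, THF, rt → 40 °C
Reagents that add atoms: 4-methylbenzenesulfonohydrazide, Cc1ccc(cc1)S(=O)(=O)NN
Why: Condensation of the hydrazide with the enone carbonyl gives the tosylhydrazone under neutral conditions that spare the silyl enol ether and do not enolise C4a.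

**Step 7**
Reactants: 12 N'-[(4aS,8aS)-6-[(tert-butyldimethylsilyl)oxy]-2,5,5,7-tetramethyl-4a,5,8,8a-tetrahydronaphthalen-1(4H)-ylidene]-4-methylbenzenesulfonohydrazide
Product: 14 tert-butyl(dimethyl){[(4aR,8aS)-1,1,3,6-tetramethyl-1,4,4a,7,8,8a-hexahydronaphthalen-2-yl]oxy}silane, via allylic diazene 13 (not isolated)
Conditions: catecholborane, CHCl3, 0 °C; then NaOAc·3H2O, reflux
Reagents that add atoms: none
Why: Kabalka reduction: catecholborane adds hydride 1,2 to the C=N, loss of sulfinate gives the allylic diazene, and its retro-ene loss of N2 delivers H to C7 with 1,3-transposition of the alkene to C5=C6, so ring B reaches its final form and no new stereocentre arises.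

**Step 8**
Reactants: 14 tert-butyl(dimethyl){[(4aR,8aS)-1,1,3,6-tetramethyl-1,4,4a,7,8,8a-hexahydronaphthalen-2-yl]oxy}silane
Product: 15 (4aR,8aS)-1,1,3,6-tetramethyl-1,4,4a,7,8,8a-hexahydronaphthalen-2-yl trifluoromethanesulfonate
Conditions: CsF, PhNTf2, DME, rt
Reagents that add atoms: N-phenylbis(trifluoromethanesulfonimide), O=S(=O)(N(c1ccccc1)S(=O)(=O)C(F)(F)F)C(F)(F)F
Why: Fluoride unmasks the ring-A enolate, which can only be the C2=C3 enolate because C1 is quaternary, and PhNTf2 O-triflates it (enol triflate from a silyl enol ether).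

**Step 9**
Reactants: 15 (4aR,8aS)-1,1,3,6-tetramethyl-1,4,4a,7,8,8a-hexahydronaphthalen-2-yl trifluoromethanesulfonate
Product: 16 (4aR,8aS)-2-ethenyl-1,1,3,6-tetramethyl-1,4,4a,7,8,8a-hexahydronaphthalene
Conditions: CH2=CHSnBu3, Pd(PPh3)4 (5 mol %), LiCl, THF, reflux
Reagents that add atoms: tributyl(ethenyl)stannane, C=C[Sn](CCCC)(CCCC)CCCC
Why: Stille coupling of the hindered enol triflate (LiCl-promoted) installs the vinyl group that will become the ethylene linker.

**Step 10**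
Reactants: 17 pent-4-yn-1-ol
Product: 18 4-iodopent-4-en-1-ol
Conditions: NaI, TMSCl, H2O, MeCN, rt
Reagents that add atoms: sodium iodide, [Na+].[I-]
Why: Markovnikov hydroiodination of the terminal alkyne by HI generated in situ gives the 2-iodoalk-1-ene.

**Step 11**
Reactants: 18 4-iodopent-4-en-1-ol
Product: 19 4-iodopent-4-enal
Conditions: Dess–Martin periodinane, NaHCO3, CH2Cl2, 0 °C → rt
Reagents that add atoms: none
Why: Dess–Martin oxidation takes the primary alcohol to the aldehyde under buffered conditions that leave the vinyl iodide alone.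

**Step 12**
Reactants: 20 (4R)-4-benzyl-3-propanoyl-1,3-oxazolidin-2-one; 19 4-iodopent-4-enal
Product: 22 (4R)-4-benzyl-3-[(2R,3S)-3-hydroxy-6-iodo-2-methylhept-6-enoyl]-1,3-oxazolidin-2-one, via (Z)-boron enolate 21 (not isolated)
Conditions: Bu2BOTf, iPr2NEt, CH2Cl2, −78 → 0 °C; 19, −78 → 0 °C; then pH 7 buffer, MeOH, 30% H2O2
Reagents that add atoms: none
Why: Evans syn aldol: the (Z)-boron enolate adds through a Zimmerman–Traxler chair on the enolate face opposite the benzyl group of the (R)-auxiliary, which sets Cα (R) and the carbinol carbon (S) in one step.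

**Step 13**
Reactants: 22 (4R)-4-benzyl-3-[(2R,3S)-3-hydroxy-6-iodo-2-methylhept-6-enoyl]-1,3-oxazolidin-2-one
Product: 23 (2S,3S)-6-iodo-2-methylhept-6-ene-1,3-diol
Conditions: LiBH4, MeOH, THF, 0 °C
Reagents that add atoms: none
Why: Reductive cleavage of the imide by LiBH4 gives the primary alcohol and returns the auxiliary, with the vinyl iodide and both stereocentres untouched (the descriptor at C2 changes only through CIP priorities).

**Step 14**
Reactants: 23 (2S,3S)-6-iodo-2-methylhept-6-ene-1,3-diol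
Product: 24 (2S,3S)-1-[(tert-butyldimethylsilyl)oxy]-6-iodo-2-methylhept-6-en-3-ol
Conditions: TBSCl, imidazole, CH2Cl2, −20 → 0 °C
Reagents that add atoms: tert-butylchlorodimethylsilane, CC(C)(C)[Si](C)(C)Cl
Why: Silylation is selective for the primary over the β-branched secondary hydroxyl.

**Step 15**
Reactants: 16 (4aR,8aS)-2-ethenyl-1,1,3,6-tetramethyl-1,4,4a,7,8,8a-hexahydronaphthalene; 24 (2S,3S)-1-[(tert-butyldimethylsilyl)oxy]-6-iodo-2-methylhept-6-en-3-ol
Product: 26 (2S,3S)-1-[(tert-butyldimethylsilyl)oxy]-2-methyl-6-methylidene-8-[(4aR,8aS)-1,1,3,6-tetramethyl-1,4,4a,7,8,8a-hexahydronaphthalen-2-yl]octan-3-ol, via alkylborane 25 (not isolated)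
Conditions: 9-BBN-H, THF, 0 °C → rt; then 24, Pd(dppf)Cl2 (5 mol %), AsPh3, Cs2CO3, DMF/H2O, rt
Reagents that add atoms: none
Why: 9-BBN hydroborates only the monosubstituted vinyl group (anti-Markovnikov), and B-alkyl Suzuki–Miyaura coupling of the primary alkylborane with the 2-iodoalkene forms the C(sp3)–C(sp2) bond and delivers the 1,1-disubstituted alkene at the future C6′.

**Step 16**
Reactants: 26 (2S,3S)-1-[(tert-butyldimethylsilyl)oxy]-2-methyl-6-methylidene-8-[(4aR,8aS)-1,1,3,6-tetramethyl-1,4,4a,7,8,8a-hexahydronaphthalen-2-yl]octan-3-ol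
Product: 27 (2S,3S)-1-[(tert-butyldimethylsilyl)oxy]-2-methyl-6-methylidene-8-[(4aR,8aS)-1,1,3,6-tetramethyl-1,4,4a,7,8,8a-hexahydronaphthalen-2-yl]octan-3-yl methanesulfonate
Conditions: MsCl, Et3N, CH2Cl2, 0 °C
Reagents that add atoms: methanesulfonyl chloride, CS(=O)(=O)Cl
Why: O-Sulfonylation with retention turns the secondary hydroxyl at the future C3′ into a leaving group.

**Step 17**
Reactants: 27 (2S,3S)-1-[(tert-butyldimethylsilyl)oxy]-2-methyl-6-methylidene-8-[(4aR,8aS)-1,1,3,6-tetramethyl-1,4,4a,7,8,8a-hexahydronaphthalen-2-yl]octan-3-yl methanesulfonate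
Product: 28 (2S,3S,6R)-1-[(tert-butyldimethylsilyl)oxy]-2,6-dimethyl-8-[(4aR,8aS)-1,1,3,6-tetramethyl-1,4,4a,7,8,8a-hexahydronaphthalen-2-yl]-6-[(triethylsilyl)peroxy]octan-3-yl methanesulfonate
Conditions: Co(thd)2 (10 mol %), O2 (1 atm), Et3SiH, ClCH2CH2Cl, rt
Reagents that add atoms: oxygen, O=O; triethylsilane, CC[SiH](CC)CC
Why: Mukaiyama–Isayama hydroperoxysilylation: Co–H hydrogen-atom transfer to the least hindered, 1,1-disubstituted alkene gives the tertiary radical, which traps O2 and is silylated (Markovnikov); the radical is planar, so 28 should form together with its C6 epimer, and the trisubstituted ring-B and tetrasubstituted ring-A alkenes should react far more slowly.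

**Step 18**
Reactants: 28 (2S,3S,6R)-1-[(tert-butyldimethylsilyl)oxy]-2,6-dimethyl-8-[(4aR,8aS)-1,1,3,6-tetramethyl-1,4,4a,7,8,8a-hexahydronaphthalen-2-yl]-6-[(triethylsilyl)peroxy]octan-3-yl methanesulfonate
Product: 31 (2S)-2-[(3R,6R)-6-methyl-6-{2-[(4aR,8aS)-1,1,3,6-tetramethyl-1,4,4a,7,8,8a-hexahydronaphthalen-2-yl]ethyl}-1,2-dioxan-3-yl]propan-1-ol, via hydroperoxide 29 (not isolated), via silyl ether dioxane 30 (not isolated)
Conditions: TBAF, THF, 0 °C → rt
Reagents that add atoms: none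
Why: Fluoride cleaves the labile Si–OO bond first, the tertiary peroxide anion displaces the secondary mesylate in a 6-exo-tet SN2 closure with inversion (S → R at C3′; intramolecular alkylation of a hydroperoxide), and the same reagent then removes the TBS ether; the cis/trans dioxanes that differ at C6′ are separated here by chromatography.

**Step 19**
Reactants: 31 (2S)-2-[(3R,6R)-6-methyl-6-{2-[(4aR,8aS)-1,1,3,6-tetramethyl-1,4,4a,7,8,8a-hexahydronaphthalen-2-yl]ethyl}-1,2-dioxan-3-yl]propan-1-ol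
Product: 33 (2R)-2-[(3R,6R)-6-methyl-6-{2-[(4aR,8aS)-1,1,3,6-tetramethyl-1,4,4a,7,8,8a-hexahydronaphthalen-2-yl]ethyl}-1,2-dioxan-3-yl]propanoic acid, via aldehyde 32 (not isolated)
Conditions: TEMPO (20 mol %), PhI(OAc)2, MeCN/H2O, rt
Reagents that add atoms: water, O
Why: Oxoammonium (TEMPO/PhI(OAc)2) oxidation takes the primary alcohol through the aldehyde hydrate to the acid without strong acid, base or metal that could harm the peroxide, the alkenes or the α-stereocentre.

**Step 20**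
Reactants: 33 (2R)-2-[(3R,6R)-6-methyl-6-{2-[(4aR,8aS)-1,1,3,6-tetramethyl-1,4,4a,7,8,8a-hexahydronaphthalen-2-yl]ethyl}-1,2-dioxan-3-yl]propanoic acid
Product: 34 methyl (2R)-2-[(3R,6R)-6-methyl-6-{2-[(4aR,8aS)-1,1,3,6-tetramethyl-1,4,4a,7,8,8a-hexahydronaphthalen-2-yl]ethyl}-1,2-dioxan-3-yl]propanoate
Conditions: TMSCHN2, PhMe/MeOH, 0 °C
Reagents that add atoms: (trimethylsilyl)diazomethane, C[Si](C)(C)C=[N+]=[N-]
Why: O-Methylation of the acid with trimethylsilyldiazomethane gives the methyl ester under neutral conditions, with no stereocentre affected.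

**Compound list**
1 | 2,4-dimethylpentan-3-one | CC(C)C(=O)C(C)C | starting material
2 | 2-bromo-2,4-dimethylpentan-3-one | CC(C)C(=O)C(C)(C)Br | intermediate
3 | 2,4-dimethylpent-1-en-3-one | CC(C)C(=O)C(C)=C | intermediate
4 | tert-butyl[(2,4-dimethylpenta-1,3-dien-3-yl)oxy]dimethylsilane | CC(C)=C(O[Si](C)(C)C(C)(C)C)C(C)=C | intermediate
5 | cyclopent-2-en-1-one | O=C1C=CCC1 | starting material
6 | 4-[(1S)-3-[(tert-butyldimethylsilyl)oxy]cyclopent-2-en-1-yl]-2,4-dimethylpent-1-en-3-one (Michael adduct) | C=C(C)C(=O)C(C)(C)[C@H]1CCC(O[Si](C)(C)C(C)(C)C)=C1 | intermediate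
7 | (3aS,7aS)-5-[(tert-butyldimethylsilyl)oxy]-4,4,6-trimethyl-2,3,3a,4,7,7a-hexahydro-1H-inden-1-one | CC(C)(C)[Si](C)(C)OC1=C(C)C[C@@H]2C(=O)CC[C@@H]2C1(C)C | intermediate
8 | lithium (3aS,7aS)-5-[(tert-butyldimethylsilyl)oxy]-4,4,6-trimethyl-3a,4,7,7a-tetrahydro-3H-inden-1-olate (lithium enolate of 7) | CC(C)(C)[Si](C)(C)OC1=C(C)C[C@@H]2C(O[Li])=CC[C@@H]2C1(C)C | intermediate
9 | (3aS,7aS)-5-[(tert-butyldimethylsilyl)oxy]-4,4,6-trimethyl-1-[(trimethylsilyl)oxy]-3a,4,7,7a-tetrahydro-3H-indene | CC(C)(C)[Si](C)(C)OC1=C(C)C[C@@H]2C(O[Si](C)(C)C)=CC[C@@H]2C1(C)C | intermediate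
10 | carbene adduct of 9: 6-chloro-6-methyl-1-(trimethylsilyloxy)bicyclo[3.1.0]hexane fused to ring A, ring fusion as in 9, epimers at the three cyclopropane carbons | CC(C)(C)[Si](C)(C)OC1=C(C)C[C@@H]2C3(O[Si](C)(C)C)C(C)(Cl)C3C[C@@H]2C1(C)C | intermediate
11 | (4aS,8aS)-6-[(tert-butyldimethylsilyl)oxy]-2,5,5,7-tetramethyl-4a,5,8,8a-tetrahydronaphthalen-1(4H)-one | CC(C)(C)[Si](C)(C)OC1=C(C)C[C@@H]2C(=O)C(C)=CC[C@@H]2C1(C)C | intermediate
12 | N'-[(4aS,8aS)-6-[(tert-butyldimethylsilyl)oxy]-2,5,5,7-tetramethyl-4a,5,8,8a-tetrahydronaphthalen-1(4H)-ylidene]-4-methylbenzenesulfonohydrazide | CC(C)(C)[Si](C)(C)OC1=C(C)C[C@@H]2C(=NNS(=O)(=O)c3ccc(C)cc3)C(C)=CC[C@@H]2C1(C)C | intermediate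
13 | allylic diazene: 14 isomer with N=NH on C5 and the alkene at C6=C7 (C5 epimers) | CC(C)(C)[Si](C)(C)OC1=C(C)C[C@@H]2C(N=N)C(C)=CC[C@@H]2C1(C)C | intermediate
14 | tert-butyl(dimethyl){[(4aR,8aS)-1,1,3,6-tetramethyl-1,4,4a,7,8,8a-hexahydronaphthalen-2-yl]oxy}silane | CC(C)(C)[Si](C)(C)OC1=C(C)C[C@@H]2C=C(C)CC[C@@H]2C1(C)C | intermediate
15 | (4aR,8aS)-1,1,3,6-tetramethyl-1,4,4a,7,8,8a-hexahydronaphthalen-2-yl trifluoromethanesulfonate | O=S(=O)(OC1=C(C)C[C@@H]2C=C(C)CC[C@@H]2C1(C)C)C(F)(F)F | intermediate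
16 | (4aR,8aS)-2-ethenyl-1,1,3,6-tetramethyl-1,4,4a,7,8,8a-hexahydronaphthalene | C=CC1=C(C)C[C@@H]2C=C(C)CC[C@@H]2C1(C)C | intermediate
17 | pent-4-yn-1-ol | C#CCCCO | starting material
18 | 4-iodopent-4-en-1-ol | C=C(I)CCCO | intermediate
19 | 4-iodopent-4-enal | C=C(I)CCC=O | intermediate
20 | (4R)-4-benzyl-3-propanoyl-1,3-oxazolidin-2-one | CCC(=O)N1C(=O)OC[C@H]1Cc1ccccc1 | starting material
21 | (Z)-dibutylboron enolate of 20 | C/C=C(\OB(CCCC)CCCC)N1C(=O)OC[C@H]1Cc1ccccc1 | intermediate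
22 | (4R)-4-benzyl-3-[(2R,3S)-3-hydroxy-6-iodo-2-methylhept-6-enoyl]-1,3-oxazolidin-2-one | O=C(N1C(=O)OC[C@H]1Cc1ccccc1)[C@H](C)[C@@H](O)CCC(I)=C | intermediate
23 | (2S,3S)-6-iodo-2-methylhept-6-ene-1,3-diol | OC[C@H](C)[C@@H](O)CCC(I)=C | intermediate
24 | (2S,3S)-1-[(tert-butyldimethylsilyl)oxy]-6-iodo-2-methylhept-6-en-3-ol | CC(C)(C)[Si](C)(C)OC[C@H](C)[C@@H](O)CCC(I)=C | intermediate
25 | 9-{2-[(4aR,8aS)-1,1,3,6-tetramethyl-1,4,4a,7,8,8a-hexahydronaphthalen-2-yl]ethyl}-9-borabicyclo[3.3.1]nonane | C1CCC2CCCC1B2CCC1=C(C)C[C@@H]2C=C(C)CC[C@@H]2C1(C)C | intermediate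
26 | (2S,3S)-1-[(tert-butyldimethylsilyl)oxy]-2-methyl-6-methylidene-8-[(4aR,8aS)-1,1,3,6-tetramethyl-1,4,4a,7,8,8a-hexahydronaphthalen-2-yl]octan-3-ol | CC(C)(C)[Si](C)(C)OC[C@H](C)[C@@H](O)CCC(=C)CCC1=C(C)C[C@@H]2C=C(C)CC[C@@H]2C1(C)C | intermediate
27 | (2S,3S)-1-[(tert-butyldimethylsilyl)oxy]-2-methyl-6-methylidene-8-[(4aR,8aS)-1,1,3,6-tetramethyl-1,4,4a,7,8,8a-hexahydronaphthalen-2-yl]octan-3-yl methanesulfonate | CC(C)(C)[Si](C)(C)OC[C@H](C)[C@@H](OS(C)(=O)=O)CCC(=C)CCC1=C(C)C[C@@H]2C=C(C)CC[C@@H]2C1(C)C | intermediate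
28 | (2S,3S,6R)-1-[(tert-butyldimethylsilyl)oxy]-2,6-dimethyl-8-[(4aR,8aS)-1,1,3,6-tetramethyl-1,4,4a,7,8,8a-hexahydronaphthalen-2-yl]-6-[(triethylsilyl)peroxy]octan-3-yl methanesulfonate (accompanied by its C6 epimer) | CC(C)(C)[Si](C)(C)OC[C@H](C)[C@@H](OS(C)(=O)=O)CC[C@](C)(OO[Si](CC)(CC)CC)CCC1=C(C)C[C@@H]2C=C(C)CC[C@@H]2C1(C)C | intermediate
29 | (2S,3S,6R)-1-[(tert-butyldimethylsilyl)oxy]-6-hydroperoxy-2,6-dimethyl-8-[(4aR,8aS)-1,1,3,6-tetramethyl-1,4,4a,7,8,8a-hexahydronaphthalen-2-yl]octan-3-yl methanesulfonate | CC(C)(C)[Si](C)(C)OC[C@H](C)[C@@H](OS(C)(=O)=O)CC[C@](C)(OO)CCC1=C(C)C[C@@H]2C=C(C)CC[C@@H]2C1(C)C | intermediate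
30 | tert-butyl(dimethyl){(2S)-2-[(3R,6R)-6-methyl-6-{2-[(4aR,8aS)-1,1,3,6-tetramethyl-1,4,4a,7,8,8a-hexahydronaphthalen-2-yl]ethyl}-1,2-dioxan-3-yl]propoxy}silane | CC(C)(C)[Si](C)(C)OC[C@H](C)[C@H]1CC[C@@](C)(CCC2=C(C)C[C@@H]3C=C(C)CC[C@@H]3C2(C)C)OO1 | intermediate
31 | (2S)-2-[(3R,6R)-6-methyl-6-{2-[(4aR,8aS)-1,1,3,6-tetramethyl-1,4,4a,7,8,8a-hexahydronaphthalen-2-yl]ethyl}-1,2-dioxan-3-yl]propan-1-ol | OC[C@H](C)[C@H]1CC[C@@](C)(CCC2=C(C)C[C@@H]3C=C(C)CC[C@@H]3C2(C)C)OO1 | intermediate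
32 | (2R)-2-[(3R,6R)-6-methyl-6-{2-[(4aR,8aS)-1,1,3,6-tetramethyl-1,4,4a,7,8,8a-hexahydronaphthalen-2-yl]ethyl}-1,2-dioxan-3-yl]propanal | O=C[C@H](C)[C@H]1CC[C@@](C)(CCC2=C(C)C[C@@H]3C=C(C)CC[C@@H]3C2(C)C)OO1 | intermediate
33 | (2R)-2-[(3R,6R)-6-methyl-6-{2-[(4aR,8aS)-1,1,3,6-tetramethyl-1,4,4a,7,8,8a-hexahydronaphthalen-2-yl]ethyl}-1,2-dioxan-3-yl]propanoic acid | OC(=O)[C@H](C)[C@H]1CC[C@@](C)(CCC2=C(C)C[C@@H]3C=C(C)CC[C@@H]3C2(C)C)OO1 | intermediate
34 | methyl (2R)-2-[(3R,6R)-6-methyl-6-{2-[(4aR,8aS)-1,1,3,6-tetramethyl-1,4,4a,7,8,8a-hexahydronaphthalen-2-yl]ethyl}-1,2-dioxan-3-yl]propanoate | COC(=O)[C@H](C)[C@H]1CC[C@@](C)(CCC2=C(C)C[C@@H]3C=C(C)CC[C@@H]3C2(C)C)OO1 | target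

**Totals**
Total step count: 20. Longest linear sequence: 15 steps (steps 1–9, then 15–20); the side-chain branch (steps 10–14) joins at step 15.

**Steps most likely to fail**

Step 3. The hindered Me2C= terminus of 4 may add too slowly to the catalyst-bound enone, the sequence may stall after the first Michael addition, or the facial selectivity may be low or of the wrong sense. The fallback replaces catalyst control by substrate control and runs from 4 back to 7. Diene 4 is combined with purchased (R)-4-[(tert-butyldimethylsilyl)oxy]cyclopent-2-en-1-one (CC(C)(C)[Si](C)(C)O[C@@H]1CC(=O)C=C1) under an achiral Lewis acid (Me2AlCl, CH2Cl2, −78 °C). The same Michael/Michael annulation then takes place anti to the silyloxy group and should give (3R,3aS,7aS)-3,5-bis[(tert-butyldimethylsilyl)oxy]-4,4,6-trimethyl-2,3,3a,4,7,7a-hexahydro-1H-inden-1-one F1. Mild E1cB loss of silanol (DBU, CH2Cl2, 0 °C) gives (3aS,7aS)-5-[(tert-butyldimethylsilyl)oxy]-4,4,6-trimethyl-3a,4,7,7a-tetrahydro-1H-inden-1-one F2. Hydrogenation of the enone double bond alone (H2, Pd/C, EtOAc; the tetrasubstituted silyl enol ether is inert) returns 7.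

Step 5. The carbenoid may add to the ring-A enol ether, the cyclopropane epimer with exo chlorine may ionise too slowly, or the ring fusion next to the new carbonyl may epimerise during thermolysis. The fallback brings in C6 and its methyl in two separate events and runs from 9 back to 11. Dibromocarbene (CHBr3, KOtBu, pentane, −20 °C; no organolithium, and one bromine is always endo) adds to 9 to give the 6,6-dibromo-1-(trimethylsilyloxy)bicyclo[3.1.0]hexane adduct F3. This opens on gentle warming to (4aS,8aS)-2-bromo-6-[(tert-butyldimethylsilyl)oxy]-5,5,7-trimethyl-4a,5,8,8a-tetrahydronaphthalen-1(4H)-one F4. Stille methylation of the α-bromoenone (Me4Sn, Pd(PPh3)4, CuI, DMF) then gives 11.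

Step 17. Hydrogen-atom transfer may also reach the trisubstituted ring-B alkene (over-peroxidation), and the planar radical gives no facial control at C6′. The fallback forms the C6′–O bond by an ionic, tether-directed cyclisation and runs from 27 back to 30. Displacement of the mesylate of 27 by hydroperoxide anion (50% H2O2, KOH, MeOH, 0 °C → rt; inversion) gives (2S,3R)-1-[(tert-butyldimethylsilyl)oxy]-2-methyl-6-methylidene-8-[(4aR,8aS)-1,1,3,6-tetramethyl-1,4,4a,7,8,8a-hexahydronaphthalen-2-yl]octan-3-yl hydroperoxide F5. Cycloperoxymercuration (Hg(OAc)2, cat. HClO4, CH2Cl2), in which only the alkene within reach of the tethered OOH is captured 6-exo, gives the (acetoxymercurio)methyl dioxane F6. Demercuration (NaBH4, aq. NaOH, 0 °C) gives 30, again as both C6′ epimers, which then enters the desilylation of step 18.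

**Further compounds**
F1 | step 3 | (3R,3aS,7aS)-3,5-bis[(tert-butyldimethylsilyl)oxy]-4,4,6-trimethyl-2,3,3a,4,7,7a-hexahydro-1H-inden-1-one | CC(C)(C)[Si](C)(C)OC1=C(C)C[C@@H]2C(=O)C[C@@H](O[Si](C)(C)C(C)(C)C)[C@@H]2C1(C)C
F2 | step 3 | (3aS,7aS)-5-[(tert-butyldimethylsilyl)oxy]-4,4,6-trimethyl-3a,4,7,7a-tetrahydro-1H-inden-1-one | CC(C)(C)[Si](C)(C)OC1=C(C)C[C@@H]2C(=O)C=C[C@@H]2C1(C)C
F3 | step 5 | dibromocarbene adduct of 9: 6,6-dibromo-1-(trimethylsilyloxy)bicyclo[3.1.0]hexane fused to ring A, ring fusion as in 9 | CC(C)(C)[Si](C)(C)OC1=C(C)C[C@@H]2C3(O[Si](C)(C)C)C(Br)(Br)C3C[C@@H]2C1(C)C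
F4 | step 5 | (4aS,8aS)-2-bromo-6-[(tert-butyldimethylsilyl)oxy]-5,5,7-trimethyl-4a,5,8,8a-tetrahydronaphthalen-1(4H)-one | CC(C)(C)[Si](C)(C)OC1=C(C)C[C@@H]2C(=O)C(Br)=CC[C@@H]2C1(C)C
F5 | step 17 | (2S,3R)-1-[(tert-butyldimethylsilyl)oxy]-2-methyl-6-methylidene-8-[(4aR,8aS)-1,1,3,6-tetramethyl-1,4,4a,7,8,8a-hexahydronaphthalen-2-yl]octan-3-yl hydroperoxide | CC(C)(C)[Si](C)(C)OC[C@H](C)[C@H](OO)CCC(=C)CCC1=C(C)C[C@@H]2C=C(C)CC[C@@H]2C1(C)C
F6 | step 17 | {[(3R,6R)-3-{(2S)-1-[(tert-butyldimethylsilyl)oxy]propan-2-yl}-6-{2-[(4aR,8aS)-1,1,3,6-tetramethyl-1,4,4a,7,8,8a-hexahydronaphthalen-2-yl]ethyl}-1,2-dioxan-6-yl]methyl}mercury acetate (with its C6 epimer) | CC(C)(C)[Si](C)(C)OC[C@H](C)[C@H]1CC[C@@](C[Hg]OC(C)=O)(CCC2=C(C)C[C@@H]3C=C(C)CC[C@@H]3C2(C)C)OO1
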